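Everything rests on opening the 3(2H)-furanone that bridges the ten-membered carbocycle (germacrane numbering: ring O, quaternary C4, carbonyl C3, C2, C1). Its C3–C4 bond is an acyloin bond and its O–C1 bond the oxa-Michael bond of an ynone, so one carbene-catalysed operation on an open-chain keto-ynal closes the carbocycle by crossed benzoin addition and the furanone by 5-endo-dig attack of the new tertiary alkoxide, setting the C4 stereocentre. The precursor is a 2-acetonyl-3,4-disubstituted furan that already carries both esters; the furan is a latent (E)-ylidenebutenolide, unveiled afterwards by singlet oxygen and dehydration.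

Key step: step 13

Locants: C1 (furanone carbon bonded to ring O and C10), C2 (furanone CH), C3 (furanone C=O), C4 (quaternary, bears the C15 methyl and ring O), C5 (ylidene CH), C6/C7/C11/C12 (lactone γ, β, α and carbonyl carbons), C8 (CH bearing the senecioate), C9 (CH2), C10 (CH bearing the C14 methyl), C13 (CH2OAc).

Remark: the sense of induction of the (R)-bisphosphine in step 7 and of the (5aS,10bR)-triazolium salt in step 13 is assigned by analogy with simpler substrates; if either should favour the epimer, its mirror-image form is used.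

Step 1
Reactants: 1 furan-3,4-diyldimethanol
Product: 2 (4-{[(triethylsilyl)oxy]methyl}furan-3-yl)methanol
Conditions: NaH (1.0 equiv), THF, 0 °C to rt; Et3SiCl (1.0 equiv), rt
Reagents that add atoms: chlorotriethylsilane, CC[Si](Cl)(CC)CC
Why: O-silylation of the sparingly soluble monosodium alkoxide of a symmetric diol should stop at the monosilyl ether.

Step 2
Reactants: 2 (4-{[(triethylsilyl)oxy]methyl}furan-3-yl)methanol; 3 (S)-2-methyloxirane
Product: 5 (2S)-1-[3-(hydroxymethyl)-4-{[(triethylsilyl)oxy]methyl}furan-2-yl]propan-2-ol, via dilithiated furylmethanolate 4 (not isolated)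
Conditions: n-BuLi (2.2 equiv), THF, −78 to 0 °C; then 3 (1.5 equiv), 0 °C to rt; aq. NH4Cl
Reagents that add atoms: none
Why: Alkoxide-directed ortho-lithiation should metalate the furan α-position next to the CH2OLi group, and SN2 opening of the epoxide at its CH2 terminus leaves the carbinol stereocentre of 3 untouched.

Step 3
Reactants: 5 (2S)-1-[3-(hydroxymethyl)-4-{[(triethylsilyl)oxy]methyl}furan-2-yl]propan-2-ol
Product: 7 (6S)-6-methyl-3-{[(triethylsilyl)oxy]methyl}-6,7-dihydro-4H-furo[3,2-c]pyran-4-one, via lactol 6 (not isolated)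
Conditions: 2,2,6,6-tetramethylpiperidin-1-oxyl (20 mol%), PhI(OAc)2 (2.5 equiv), CH2Cl2, rt
Reagents that add atoms: none
Why: Oxoammonium-mediated oxidative lactonisation: the primary furylmethanol should be oxidised first, the aldehyde is trapped by the secondary hydroxyl as lactol 6, and a second oxidation gives the δ-lactone.

Step 4
Reactants: 7 (6S)-6-methyl-3-{[(triethylsilyl)oxy]methyl}-6,7-dihydro-4H-furo[3,2-c]pyran-4-one; 8 (E)-1-bromoprop-1-ene
Product: 10 (2E)-1-{2-[(2S)-2-hydroxypropyl]-4-{[(triethylsilyl)oxy]methyl}furan-3-yl}but-2-en-1-one, via (E)-prop-1-enyllithium 9 (not isolated)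
Conditions: 8, t-BuLi (2.0 equiv), Et2O, −78 °C; then 7, THF, −78 °C; aq. NH4Cl
Reagents that add atoms: none
Why: Bromine–lithium exchange proceeds with retention of alkene geometry, and the vinyllithium should add once to the lactone (acyl substitution arrested at the lithium lactolate), releasing the C4 hydroxyl and the (E)-enone on work-up.

Step 5
Reactants: 10 (2E)-1-{2-[(2S)-2-hydroxypropyl]-4-{[(triethylsilyl)oxy]methyl}furan-3-yl}but-2-en-1-one
Product: 11 (2E)-1-{2-[(2S)-2-{[tert-butyl(dimethyl)silyl]oxy}propyl]-4-{[(triethylsilyl)oxy]methyl}furan-3-yl}but-2-en-1-one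
Conditions: TBSCl, imidazole, DMF, rt
Reagents that add atoms: tert-butylchlorodimethylsilane, CC(C)(C)[Si](C)(C)Cl
Why: Imidazole-mediated silylation of the secondary alcohol, needed so that no free hydroxyl competes in the rhodium step.

Step 6
Reactants: 11 (2E)-1-{2-[(2S)-2-{[tert-butyl(dimethyl)silyl]oxy}propyl]-4-{[(triethylsilyl)oxy]methyl}furan-3-yl}but-2-en-1-one; 12 tert-butyl(dimethyl)(prop-2-yn-1-yloxy)silane
Product: 14 (5E)-1-{[tert-butyl(dimethyl)silyl]oxy}-4-{2-[(2S)-2-{[tert-butyl(dimethyl)silyl]oxy}propyl]-4-{[(triethylsilyl)oxy]methyl}furan-3-yl}hept-5-en-2-yn-4-ol (both carbinol epimers), via lithium acetylide 13 (not isolated)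
Conditions: 12, n-BuLi, THF, −78 °C; then 11, −78 to −40 °C; aq. NH4Cl
Reagents that add atoms: none
Why: 1,2-Addition of a lithium acetylide to the enone carbonyl; the new carbinol centre forms as a mixture, which is irrelevant because it is destroyed in step 7.

Step 7
Reactants: 14 (5E)-1-{[tert-butyl(dimethyl)silyl]oxy}-4-{2-[(2S)-2-{[tert-butyl(dimethyl)silyl]oxy}propyl]-4-{[(triethylsilyl)oxy]methyl}furan-3-yl}hept-5-en-2-yn-4-ol
Product: 15 (3S)-6-{[tert-butyl(dimethyl)silyl]oxy}-1-{2-[(2S)-2-{[tert-butyl(dimethyl)silyl]oxy}propyl]-4-{[(triethylsilyl)oxy]methyl}furan-3-yl}-3-methylhex-4-yn-1-one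
Conditions: [Rh(OH)(cod)]2 (2.5 mol%), (R)-2,2'-bis(diphenylphosphino)-1,1'-binaphthyl (6 mol%), toluene, 60 °C
Reagents that add atoms: none
Why: Rhodium-catalysed asymmetric rearrangement of an alkynyl alkenyl carbinol: β-alkynyl elimination from the rhodium alkoxide releases enone and alkynylrhodium, which recombine by conjugate alkynylation, the bisphosphine selecting the enone face and so setting C10 (S).

Step 8
Reactants: 15 (3S)-6-{[tert-butyl(dimethyl)silyl]oxy}-1-{2-[(2S)-2-{[tert-butyl(dimethyl)silyl]oxy}propyl]-4-{[(triethylsilyl)oxy]methyl}furan-3-yl}-3-methylhex-4-yn-1-one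
Product: 17 (1S,3S)-6-{[tert-butyl(dimethyl)silyl]oxy}-1-{2-[(2S)-2-{[tert-butyl(dimethyl)silyl]oxy}propyl]-4-(hydroxymethyl)furan-3-yl}-3-methylhex-4-yn-1-ol, via triethylsilyl-protected alcohol 16 (not isolated)
Conditions: (3aR)-1-methyl-3,3-diphenyltetrahydro-1H,3H-pyrrolo[1,2-c][1,3,2]oxazaborole (0.3 equiv), BH3·SMe2 (1.2 equiv), THF, −20 °C; then MeOH, pyridinium p-toluenesulfonate (0.2 equiv), 0 °C to rt
Reagents that add atoms: none
Why: Corey–Bakshi–Shibata reduction with the furyl group as the large substituent should set C8 (S) under catalyst control, and mild acid methanolysis in the same flask should cleave only the primary triethylsilyl ether.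

Step 9
Reactants: 17 (1S,3S)-6-{[tert-butyl(dimethyl)silyl]oxy}-1-{2-[(2S)-2-{[tert-butyl(dimethyl)silyl]oxy}propyl]-4-(hydroxymethyl)furan-3-yl}-3-methylhex-4-yn-1-ol
Product: 18 {5-[(2S)-2-{[tert-butyl(dimethyl)silyl]oxy}propyl]-4-[(1S,3S)-6-{[tert-butyl(dimethyl)silyl]oxy}-1-hydroxy-3-methylhex-4-yn-1-yl]furan-3-yl}methyl acetate
Conditions: AcCl (1.1 equiv), 2,4,6-collidine, CH2Cl2, −78 °C
Reagents that add atoms: acetyl chloride, CC(=O)Cl
Why: Selective acylation of the primary over the hindered secondary furylic hydroxyl with a hindered pyridine base at low temperature.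

Step 10
Reactants: 18 {5-[(2S)-2-{[tert-butyl(dimethyl)silyl]oxy}propyl]-4-[(1S,3S)-6-{[tert-butyl(dimethyl)silyl]oxy}-1-hydroxy-3-methylhex-4-yn-1-yl]furan-3-yl}methyl acetate; 19 3-methylbut-2-enoyl chloride
Product: 20 (1S,3S)-1-{4-(acetoxymethyl)-2-[(2S)-2-{[tert-butyl(dimethyl)silyl]oxy}propyl]furan-3-yl}-6-{[tert-butyl(dimethyl)silyl]oxy}-3-methylhex-4-yn-1-yl 3-methylbut-2-enoate
Conditions: 19 (1.5 equiv), pyridine, 4-(dimethylamino)pyridine (10 mol%), CH2Cl2, 0 °C to rt
Reagents that add atoms: none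
Why: Nucleophile-catalysed acylation (acylpyridinium) of the remaining secondary alcohol with retention at C8; pyridine in place of a trialkylamine should avoid deconjugation through a vinylketene.

Step 11
Reactants: 20 (1S,3S)-1-{4-(acetoxymethyl)-2-[(2S)-2-{[tert-butyl(dimethyl)silyl]oxy}propyl]furan-3-yl}-6-{[tert-butyl(dimethyl)silyl]oxy}-3-methylhex-4-yn-1-yl 3-methylbut-2-enoate
Product: 21 (1S,3S)-1-{4-(acetoxymethyl)-2-[(2S)-2-hydroxypropyl]furan-3-yl}-6-hydroxy-3-methylhex-4-yn-1-yl 3-methylbut-2-enoate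
Conditions: HF·pyridine, pyridine, THF, 0 °C to rt
Reagents that add atoms: none
Why: Fluoride-mediated desilylation removes both tert-butyldimethylsilyl ethers while the buffered medium spares the two esters.

Step 12
Reactants: 21 (1S,3S)-1-{4-(acetoxymethyl)-2-[(2S)-2-hydroxypropyl]furan-3-yl}-6-hydroxy-3-methylhex-4-yn-1-yl 3-methylbut-2-enoate
Product: 22 (1S,3S)-1-[4-(acetoxymethyl)-2-(2-oxopropyl)furan-3-yl]-3-methyl-6-oxohex-4-yn-1-yl 3-methylbut-2-enoate
Conditions: Dess–Martin periodinane (3.0 equiv), NaHCO3, CH2Cl2, 0 °C to rt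
Reagents that add atoms: none
Why: Dess–Martin oxidation converts the propargylic primary alcohol into the ynal and the secondary alcohol into the methyl ketone under neutral conditions without touching furan or esters.

Step 13
Reactants: 22 (1S,3S)-1-[4-(acetoxymethyl)-2-(2-oxopropyl)furan-3-yl]-3-methyl-6-oxohex-4-yn-1-yl 3-methylbut-2-enoate
Product: 24 (4S,8S,10S)-13-acetoxy-8-(3-methylbut-2-enoyloxy)-1,4:6,12-diepoxygermacra-1,6,11-trien-3-one (furan-fused furanone macrocycle), via hydroxy ynone 23 (not isolated)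
Conditions: (5aS,10bR)-2-(pentafluorophenyl)-5a,10b-dihydro-4H,6H-indeno[2,1-b][1,2,4]triazolo[4,3-d][1,4]oxazin-2-ium tetrafluoroborate (20 mol%), i-Pr2NEt (1.0 equiv), 4 Å molecular sieves, toluene (2 mM, 22 added over 12 h), 40 °C
Reagents that add atoms: none
Why: Proposed new method: the triazolylidene adds to the ynal carbon C3 to give an enaminol (acyl-anion equivalent) whose C3 attacks the C4 methyl ketone (10-exo-trig), and after release of the carbene the tertiary alkoxide of hydroxy ynone 23 adds to C1 of the ynone (5-endo-dig oxa-Michael, which also completes the nine-membered oxacycle), so that the C3–C4 and O–C1 bonds, the carbocycle and the furanone arise in one flask. The closest known reactions are the carbene-catalysed intramolecular crossed benzoin of aldehydes with ketones (five- and six-membered rings) and the carbene-catalysed annulation of ynals with activated ketones to 3(2H)-furanones; a ten-membered closure onto an unactivated ketone is without precedent. The new stereocentre C4 is set in the C–C bond formation by the chiral triazolylidene, which selects the ketone face, and because the benzoin addition is reversible while the oxa-Michael closure is not, a mismatched adduct can revert. The step needs acyl-anion over redox (acyl azolium) reactivity of the ynal, which the electron-poor N-pentafluorophenyl carbene and an aprotic medium free of nucleophiles should secure, and ring closure over oligomerisation, which syringe-pump dilution and the ortho disposition of the two chains on the furan should secure. The weak amine base limits epimerisation at the propargylic C10–H.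

Step 14
Reactants: 24 (4S,8S,10S)-13-acetoxy-8-(3-methylbut-2-enoyloxy)-1,4:6,12-diepoxygermacra-1,6,11-trien-3-one
Product: 26 (4S,8S,10S)-13-acetoxy-6-hydroxy-8-(3-methylbut-2-enoyloxy)-3-oxo-1,4-epoxygermacra-1,7(11)-dien-12,6-olide (C6 epimers), via furan endoperoxide 25 (not isolated)
Conditions: O2, 5,10,15,20-tetraphenylporphyrin (1 mol%), visible light, i-Pr2NEt (2 equiv), CH2Cl2, −78 °C to rt
Reagents that add atoms: dioxygen, O=O
Why: [4+2] Cycloaddition of singlet oxygen to the electron-rich furan gives endoperoxide 25, and base-induced Kornblum–DeLaMare rearrangement at its only bridgehead C–H (C12) should give the γ-hydroxybutenolide with the carbonyl at C12.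

Step 15
Reactants: 26 (4S,8S,10S)-13-acetoxy-6-hydroxy-8-(3-methylbut-2-enoyloxy)-3-oxo-1,4-epoxygermacra-1,7(11)-dien-12,6-olide
Product: 28 (4S,5E,8S,10S)-13-acetoxy-8-(3-methylbut-2-enoyloxy)-3-oxo-1,4-epoxygermacra-1,5,7(11)-trien-12,6-olide (target), via hemiketal mesylate 27 (not isolated)
Conditions: MsCl (1.5 equiv), Et3N (3 equiv), CH2Cl2, −20 to 0 °C
Reagents that add atoms: none
Why: Sulfonylation of the hemiketal hydroxyl and E1-type loss of methanesulfonate with deprotonation at C5 (the only adjacent C–H) dehydrates to the ylidenebutenolide; within the bridged ten-membered ring only the (5E) alkene, with C4 cis to C7, is attainable.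

Compound list
1 | furan-3,4-diyldimethanol | OCc1cocc1CO | starting material
2 | (4-{[(triethylsilyl)oxy]methyl}furan-3-yl)methanol | OCc1cocc1CO[Si](CC)(CC)CC | intermediate
3 | (S)-2-methyloxirane | C[C@H]1CO1 | starting material
4 | lithium [2-lithio-4-{[(triethylsilyl)oxy]methyl}furan-3-yl]methanolate | [Li]OCc1c([Li])occ1CO[Si](CC)(CC)CC | intermediate (not isolated)
5 | (2S)-1-[3-(hydroxymethyl)-4-{[(triethylsilyl)oxy]methyl}furan-2-yl]propan-2-ol | C[C@H](O)Cc1occ(CO[Si](CC)(CC)CC)c1CO | intermediate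
6 | (6S)-6-methyl-3-{[(triethylsilyl)oxy]methyl}-6,7-dihydro-4H-furo[3,2-c]pyran-4-ol (lactol, both anomers) | C[C@H]1Cc2occ(CO[Si](CC)(CC)CC)c2C(O)O1 | intermediate (not isolated)
7 | (6S)-6-methyl-3-{[(triethylsilyl)oxy]methyl}-6,7-dihydro-4H-furo[3,2-c]pyran-4-one | C[C@H]1Cc2occ(CO[Si](CC)(CC)CC)c2C(=O)O1 | intermediate
8 | (E)-1-bromoprop-1-ene | C/C=C/Br | starting material
9 | (E)-prop-1-en-1-yllithium | C/C=C/[Li] | intermediate (not isolated)
10 | (2E)-1-{2-[(2S)-2-hydroxypropyl]-4-{[(triethylsilyl)oxy]methyl}furan-3-yl}but-2-en-1-one | C/C=C/C(=O)c1c(CO[Si](CC)(CC)CC)coc1C[C@H](C)O | intermediate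
11 | (2E)-1-{2-[(2S)-2-{[tert-butyl(dimethyl)silyl]oxy}propyl]-4-{[(triethylsilyl)oxy]methyl}furan-3-yl}but-2-en-1-one | C/C=C/C(=O)c1c(CO[Si](CC)(CC)CC)coc1C[C@H](C)O[Si](C)(C)C(C)(C)C | intermediate
12 | tert-butyl(dimethyl)(prop-2-yn-1-yloxy)silane | C#CCO[Si](C)(C)C(C)(C)C | starting material
13 | lithium 3-{[tert-butyl(dimethyl)silyl]oxy}prop-1-yn-1-ide | [Li]C#CCO[Si](C)(C)C(C)(C)C | intermediate (not isolated)
14 | (5E)-1-{[tert-butyl(dimethyl)silyl]oxy}-4-{2-[(2S)-2-{[tert-butyl(dimethyl)silyl]oxy}propyl]-4-{[(triethylsilyl)oxy]methyl}furan-3-yl}hept-5-en-2-yn-4-ol (both carbinol epimers) | C/C=C/C(O)(C#CCO[Si](C)(C)C(C)(C)C)c1c(CO[Si](CC)(CC)CC)coc1C[C@H](C)O[Si](C)(C)C(C)(C)C | intermediate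
15 | (3S)-6-{[tert-butyl(dimethyl)silyl]oxy}-1-{2-[(2S)-2-{[tert-butyl(dimethyl)silyl]oxy}propyl]-4-{[(triethylsilyl)oxy]methyl}furan-3-yl}-3-methylhex-4-yn-1-one | O=C(C[C@H](C)C#CCO[Si](C)(C)C(C)(C)C)c1c(CO[Si](CC)(CC)CC)coc1C[C@H](C)O[Si](C)(C)C(C)(C)C | intermediate
16 | (1S,3S)-6-{[tert-butyl(dimethyl)silyl]oxy}-1-{2-[(2S)-2-{[tert-butyl(dimethyl)silyl]oxy}propyl]-4-{[(triethylsilyl)oxy]methyl}furan-3-yl}-3-methylhex-4-yn-1-ol | O[C@@H](C[C@H](C)C#CCO[Si](C)(C)C(C)(C)C)c1c(CO[Si](CC)(CC)CC)coc1C[C@H](C)O[Si](C)(C)C(C)(C)C | intermediate (not isolated)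
17 | (1S,3S)-6-{[tert-butyl(dimethyl)silyl]oxy}-1-{2-[(2S)-2-{[tert-butyl(dimethyl)silyl]oxy}propyl]-4-(hydroxymethyl)furan-3-yl}-3-methylhex-4-yn-1-ol | O[C@@H](C[C@H](C)C#CCO[Si](C)(C)C(C)(C)C)c1c(CO)coc1C[C@H](C)O[Si](C)(C)C(C)(C)C | intermediate
18 | {5-[(2S)-2-{[tert-butyl(dimethyl)silyl]oxy}propyl]-4-[(1S,3S)-6-{[tert-butyl(dimethyl)silyl]oxy}-1-hydroxy-3-methylhex-4-yn-1-yl]furan-3-yl}methyl acetate | CC(=O)OCc1coc(C[C@H](C)O[Si](C)(C)C(C)(C)C)c1[C@@H](O)C[C@H](C)C#CCO[Si](C)(C)C(C)(C)C | intermediate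
19 | 3-methylbut-2-enoyl chloride | CC(C)=CC(=O)Cl | starting material
20 | (1S,3S)-1-{4-(acetoxymethyl)-2-[(2S)-2-{[tert-butyl(dimethyl)silyl]oxy}propyl]furan-3-yl}-6-{[tert-butyl(dimethyl)silyl]oxy}-3-methylhex-4-yn-1-yl 3-methylbut-2-enoate | CC(=O)OCc1coc(C[C@H](C)O[Si](C)(C)C(C)(C)C)c1[C@@H](OC(=O)C=C(C)C)C[C@H](C)C#CCO[Si](C)(C)C(C)(C)C | intermediate
21 | (1S,3S)-1-{4-(acetoxymethyl)-2-[(2S)-2-hydroxypropyl]furan-3-yl}-6-hydroxy-3-methylhex-4-yn-1-yl 3-methylbut-2-enoate | CC(=O)OCc1coc(C[C@H](C)O)c1[C@@H](OC(=O)C=C(C)C)C[C@H](C)C#CCO | intermediate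
22 | (1S,3S)-1-[4-(acetoxymethyl)-2-(2-oxopropyl)furan-3-yl]-3-methyl-6-oxohex-4-yn-1-yl 3-methylbut-2-enoate | CC(=O)OCc1coc(CC(C)=O)c1[C@@H](OC(=O)C=C(C)C)C[C@H](C)C#CC=O | intermediate
23 | (4S,8S,10S)-13-acetoxy-4-hydroxy-8-(3-methylbut-2-enoyloxy)-6,12-epoxygermacra-6,11-dien-1-yn-3-one (furan-fused cyclodecynone) | CC(=O)OCc1c2c(C[C@](C)(O)C(=O)C#C[C@@H](C)C[C@@H]2OC(=O)C=C(C)C)oc1 | intermediate (not isolated)
24 | (4S,8S,10S)-13-acetoxy-8-(3-methylbut-2-enoyloxy)-1,4:6,12-diepoxygermacra-1,6,11-trien-3-one | CC(=O)OCc1c2c(C[C@]3(C)OC(=CC3=O)[C@@H](C)C[C@@H]2OC(=O)C=C(C)C)oc1 | intermediate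
25 | 6,12-endoperoxide of 24 (6,12-epidioxy-6,12-epoxy bridge, C7=C11 alkene) | CC(=O)OCC1=C2C3(C[C@]4(C)OC(=CC4=O)[C@@H](C)C[C@@H]2OC(=O)C=C(C)C)OOC1O3 | intermediate (not isolated)
26 | (4S,8S,10S)-13-acetoxy-6-hydroxy-8-(3-methylbut-2-enoyloxy)-3-oxo-1,4-epoxygermacra-1,7(11)-dien-12,6-olide (C6 epimers) | CC(=O)OCC1=C2C(O)(C[C@]3(C)OC(=CC3=O)[C@@H](C)C[C@@H]2OC(=O)C=C(C)C)OC1=O | intermediate
27 | 6-O-methanesulfonate of 26 | CC(=O)OCC1=C2C(OS(C)(=O)=O)(C[C@]3(C)OC(=CC3=O)[C@@H](C)C[C@@H]2OC(=O)C=C(C)C)OC1=O | intermediate (not isolated)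
28 | (4S,5E,8S,10S)-13-acetoxy-8-(3-methylbut-2-enoyloxy)-3-oxo-1,4-epoxygermacra-1,5,7(11)-trien-12,6-olide | CC(=O)OCC1=C2/C(=C\[C@]3(C)OC(=CC3=O)[C@@H](C)C[C@@H]2OC(=O)C=C(C)C)OC1=O | target

Total step count: 15. Longest linear sequence: 15 steps (1 to 28).

Steps most likely to fail

1. Step 13. Oligomerisation, or diversion of the carbene adduct into the redox manifold, may outrun the ten-membered ring closure, and facial selectivity at the ketone may be poor. Fallback: setting out from 22, the two carbonyl groups are joined reductively instead. SmI2 (2.5 equiv) in THF at −78 °C under high dilution should effect an intramolecular aldehyde–ketone pinacol coupling (ketyl addition, a known way to close medium and large rings) to give the macrocyclic propargylic 1,2-diol F1, whose C4 epimers are separated at this stage. Dess–Martin oxidation of the secondary propargylic alcohol then gives hydroxy ynone 23, which is closed by catalytic DBU in CH2Cl2 (5-endo-dig oxa-Michael addition), and the route is rejoined at 24.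

2. Step 7. β-Alkynyl elimination may be sluggish at the crowded carbinol, and enantioface discrimination of the twisted furyl enone may be weak. Fallback: setting out from 11 and 13, the alkyne is delivered by a boron reagent instead of by fragmentation of a carbinol. 13 is quenched with B(Oi-Pr)3 and then HCl in Et2O to give the diisopropyl alkynylboronate F2. F2 should add to enone 11 in a binaphthol-catalysed asymmetric conjugate alkynylboration ((R)-3,3'-diiodo-1,1'-bi-2-naphthol, 20 mol%, CH2Cl2, 40 °C; antipode chosen as for step 7), and hydrolysis of the boron enolate returns the route to 15.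

3. Step 14. Oxidation may be non-selective (ene reaction at the senecioate alkene, breakdown of the endoperoxide other than by proton abstraction at C12). Fallback: setting out from 24, the furan is opened by a halonium oxidant instead of by cycloaddition. NBS and NaHCO3 in aqueous acetone at −20 °C should give the (Z)-4-oxo-2-enal F3. Pinnick oxidation (NaClO2, NaH2PO4, 2-methylbut-2-ene, t-BuOH–water) converts its aldehyde into the keto acid F4, which closes spontaneously to its ring tautomer 26, where the route is rejoined.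

Further compounds
F1 | step 13 | (4S,8S,10S)-13-acetoxy-3,4-dihydroxy-8-(3-methylbut-2-enoyloxy)-6,12-epoxygermacra-6,11-dien-1-yne (C3 epimers) | CC(=O)OCc1c2c(C[C@](C)(O)C(O)C#C[C@@H](C)C[C@@H]2OC(=O)C=C(C)C)oc1
F2 | step 7 | dipropan-2-yl (3-{[tert-butyl(dimethyl)silyl]oxy}prop-1-yn-1-yl)boronate | CC(C)OB(OC(C)C)C#CCO[Si](C)(C)C(C)(C)C
F3 | step 14 | ring-opened (Z)-4-oxo-2-enal of 24 (C12 aldehyde and C6 ketone cis on the C7=C11 double bond) | CC(=O)OC/C(C=O)=C(/C(=O)C[C@]1(C)OC(=CC1=O)[C@@H](C)C2)[C@H]2OC(=O)C=C(C)C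
F4 | step 14 | corresponding (Z)-4-oxo-2-enoic acid (C12 carboxylic acid) | CC(=O)OC/C(C(=O)O)=C(/C(=O)C[C@]1(C)OC(=CC1=O)[C@@H](C)C2)[C@H]2OC(=O)C=C(C)C
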